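**Plan**

1. The target is (3R,3'R,6'R)-lutein bis(alpha-linolenate). Carotenoid numbering is used: ring A is the cyclohexene with the tetrasubstituted C5=C6 bond and the carbinol carbon C3; ring B (primed numbers) is the cyclohex-2-ene end with C3' and C6'.
2. Retrosynthetic cuts: both ester C–O bonds; then C11'=C12', C11=C12 and C7=C8 (three Wittig olefinations, C10 + C5 + C10 + C15); in ring A the C3–C4 bond (ring closure) and, before it, the C1–C6 bond (Ireland–Claisen union of two C5 units).
3. Enabling feature of ring A: the chain C3(carbinol)–C4H2–C5(CH3)=C6–C7. With C7 as an ester carbonyl, C4 is the gamma-carbon of the dienolate C4=C5–C6=C7(O–) and C3 is an aldehyde, so one vinylogous aldol addition closes ring A, places the double bond at C5=C6 and sets C3.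
4. Forward order: acyclic C10 aldehyde ester, then ring A (key step), then the C10, C15 and C25 phosphonium salts. Ring B is taken intact from (R)-alpha-ionone and elaborated to a C15 hydroxy aldehyde; a last Wittig reaction and a double esterification finish the route.
5. Stereochemistry: C3 from the chiral copper catalyst in the ring closure (the racemic C6 of the precursor is erased); C6' from (R)-alpha-ionone; C3' from substrate-controlled hydride addition cis to the side chain; E double bonds from Wittig and Horner–Wadsworth–Emmons steps with equilibration; Z double bonds from alpha-linolenic acid.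

Key step: step 6

Assumption: (R)-alpha-ionone of high enantiomeric purity, (2E,4E,6E)-2,7-dimethylocta-2,4,6-trienedial, ethyl (2E)-3-methyl-4-oxobut-2-enoate and alpha-linolenic acid are taken as commercial; all polyene steps are run under argon with exclusion of light.

**Step 1**
Reactants: 1 3-methylbut-2-en-1-ol; 2 3-methylbut-2-enoyl chloride
Product: 3 3-methylbut-2-en-1-yl 3-methylbut-2-enoate
Conditions: pyridine, CH2Cl2, 0 °C to rt
Reagents that add atoms: none
Why: Acylation of the primary allylic alcohol by the acid chloride (nucleophilic acyl substitution); pyridine as a weak base limits vinylketene formation, and any deconjugated ester isomer would give the same dienolate in step 2.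

**Step 2**
Reactants: 3 3-methylbut-2-en-1-yl 3-methylbut-2-enoate
Product: 6 3,3-dimethyl-2-(prop-1-en-2-yl)pent-4-enoic acid (racemic), via silyl ketene acetal 4 (not isolated), via trimethylsilyl ester 5 (not isolated)
Conditions: LiN(i-Pr)2 (commercial solution), Me3SiCl, THF/DMPU, −78 °C, then 50 °C; aq. HCl
Reagents that add atoms: none
Why: Ireland–Claisen rearrangement: gamma-deprotonation gives the ester dienolate, O-silylation gives 4, and the [3,3] shift through a chair transition state joins the alpha-carbon to the dimethyl-substituted allyl terminus, which forms the C1–C6 bond with the quaternary C1 and leaves one isopropenyl and one vinyl group (C6 is racemic, which is of no consequence).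

**Step 3**
Reactants: 6 3,3-dimethyl-2-(prop-1-en-2-yl)pent-4-enoic acid
Product: 7 methyl 3,3-dimethyl-2-(prop-1-en-2-yl)pent-4-enoate
Conditions: MeI, K2CO3, DMF, rt
Reagents that add atoms: iodomethane CI
Why: O-Alkylation of the hindered carboxylate (SN2 on iodomethane) gives the methyl ester that serves as the enolisable acyl group.

**Step 4**
Reactants: 7 methyl 3,3-dimethyl-2-(prop-1-en-2-yl)pent-4-enoate
Product: 9 methyl 5-hydroxy-3,3-dimethyl-2-(prop-1-en-2-yl)pentanoate, via pinacol boronate 8 (not isolated)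
Conditions: pinacolborane, [Ir(cod)Cl]2 (1.5 mol%), bis(diphenylphosphino)methane (3 mol%), CH2Cl2, rt; then NaBO3·4H2O, THF/H2O, rt
Reagents that add atoms: pinacolborane CC1(C)OBOC1(C)C (its boron stays only in 8); sodium perborate [Na+].[Na+].O[B-]1(O)OO[B-](O)(O)OO1
Why: Iridium-catalysed anti-Markovnikov hydroboration takes monosubstituted terminal alkenes much faster than 1,1-disubstituted ones, so the vinyl group reacts and the hindered isopropenyl group is kept, and perborate oxidation of the C–B bond gives the primary alcohol without hydrolysing the hindered ester.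

**Step 5**
Reactants: 9 methyl 5-hydroxy-3,3-dimethyl-2-(prop-1-en-2-yl)pentanoate
Product: 10 methyl 3,3-dimethyl-5-oxo-2-(prop-1-en-2-yl)pentanoate
Conditions: TEMPO (10 mol%), PhI(OAc)2, CH2Cl2, rt
Reagents that add atoms: none
Why: Oxoammonium-mediated oxidation (TEMPO/PhI(OAc)2) stops at the aldehyde and, being base-free, leaves the alkene, the ester and the acidic C6–H untouched.

**Step 6**
Reactants: 10 methyl 3,3-dimethyl-5-oxo-2-(prop-1-en-2-yl)pentanoate
Product: 11 methyl (4R)-4-hydroxy-2,6,6-trimethylcyclohex-1-ene-1-carboxylate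
Conditions: [Cu(MeCN)4]PF6 (5 mol%), (R)-DTBM-SEGPHOS (6 mol%), 2-tert-butyl-1,1,3,3-tetramethylguanidine (10 mol%), THF (0.05 M), 0 °C
Reagents that add atoms: none
Why: Proposed new method: the soft, monovalent copper–bisphosphine cation binds the ester carbonyl of 10 and the guanidine removes the doubly activated hydrogen at C6 (alpha to the ester and allylic), which gives a planar chiral copper dienolate in which the racemic C6 centre is erased, and its terminal carbon C4 then adds to the tethered aldehyde carbon C3. The closest known reaction type is the direct, copper/bisphosphine/amine-catalysed enantioselective vinylogous aldol addition of beta,gamma-unsaturated esters to aldehydes, which is intermolecular; the ring-closing version with an alpha-branched ester is the untested extension. Ring A closes in the 6-(enolendo)-exo-trig mode, which is geometrically favoured and helped by the gem-dimethyl group at C1. The new stereocentre C3 is set by the catalyst: carbon–carbon bond formation is expected with the aldehyde oxygen bound to the copper centre that carries the dienolate, so the bisphosphine surrounds the forming carbinol carbon; (R) at C3 is the required sense and the ligand antipode is taken if the sense proves opposite. The step needs gamma- over alpha-attack and aldol addition over aldehyde enolisation: alpha-attack would give a cyclobutane at a fully substituted carbon, the weak base does not enolise the neopentyl-type aldehyde, and the product cannot lactonise because that would place a double bond at a bridgehead. Because the bond formation shifts the double bond to C5=C6, the ring, the tetrasubstituted conjugated alkene and the C3 carbinol centre arise together.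

**Step 7**
Reactants: 11 methyl (4R)-4-hydroxy-2,6,6-trimethylcyclohex-1-ene-1-carboxylate
Product: 12 (1R)-4-(hydroxymethyl)-3,5,5-trimethylcyclohex-3-en-1-ol
Conditions: LiAlH4, THF, 0 °C to reflux
Reagents that add atoms: none
Why: Hydride 1,2-reduction of the hindered conjugated ester to the primary allylic alcohol, as with beta-cyclogeranate esters; the C3 carbinol centre is not touched.

**Step 8**
Reactants: 12 (1R)-4-(hydroxymethyl)-3,5,5-trimethylcyclohex-3-en-1-ol
Product: 13 {[(4R)-4-hydroxy-2,6,6-trimethylcyclohex-1-en-1-yl]methyl}triphenylphosphonium bromide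
Conditions: Ph3P·HBr, MeOH, rt
Reagents that add atoms: triphenylphosphine hydrobromide [Br-].c1ccc(cc1)[PH+](c1ccccc1)c1ccccc1
Why: Acid-mediated ionisation of the primary allylic alcohol to the allyl cation and capture by triphenylphosphine at the less hindered primary terminus (SN1-type phosphonium salt formation); the non-allylic secondary hydroxyl at C3 does not ionise.

**Step 9**
Reactants: 13 {[(4R)-4-hydroxy-2,6,6-trimethylcyclohex-1-en-1-yl]methyl}triphenylphosphonium bromide; 14 ethyl (2E)-3-methyl-4-oxobut-2-enoate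
Product: 16 ethyl (2E,4E)-5-[(4R)-4-hydroxy-2,6,6-trimethylcyclohex-1-en-1-yl]-3-methylpenta-2,4-dienoate, via phosphorus ylide 15 (not isolated)
Conditions: KOt-Bu (2.1 equiv), THF, −78 °C; 14, −78 °C to rt; then I2 (1 mol%), hexane, rt
Reagents that add atoms: none
Why: Wittig olefination of the semi-stabilised allylic ylide with the aldehyde group of 14 forms C7=C8; the hindered (7Z) isomer is disfavoured and what forms of it is equilibrated to (7E) by the trace of iodine.

**Step 10**
Reactants: 16 ethyl (2E,4E)-5-[(4R)-4-hydroxy-2,6,6-trimethylcyclohex-1-en-1-yl]-3-methylpenta-2,4-dienoate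
Product: 17 (2E,4E)-5-[(4R)-4-hydroxy-2,6,6-trimethylcyclohex-1-en-1-yl]-3-methylpenta-2,4-dien-1-ol
Conditions: i-Bu2AlH (3.5 equiv), CH2Cl2, −78 °C to 0 °C; aq. potassium sodium tartrate
Reagents that add atoms: none
Why: 1,2-Reduction of the dienoate to the primary allylic alcohol by i-Bu2AlH at low temperature, without conjugate reduction.

**Step 11**
Reactants: 17 (2E,4E)-5-[(4R)-4-hydroxy-2,6,6-trimethylcyclohex-1-en-1-yl]-3-methylpenta-2,4-dien-1-ol
Product: 18 {(2E,4E)-5-[(4R)-4-hydroxy-2,6,6-trimethylcyclohex-1-en-1-yl]-3-methylpenta-2,4-dien-1-yl}triphenylphosphonium bromide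
Conditions: Ph3P·HBr, MeOH, 0 °C to rt
Reagents that add atoms: triphenylphosphine hydrobromide [Br-].c1ccc(cc1)[PH+](c1ccccc1)c1ccccc1
Why: As in step 8, the dienylic primary alcohol ionises readily and the delocalised cation is captured by triphenylphosphine at the terminal carbon, which gives the C15 Wittig salt.

**Step 12**
Reactants: 18 {(2E,4E)-5-[(4R)-4-hydroxy-2,6,6-trimethylcyclohex-1-en-1-yl]-3-methylpenta-2,4-dien-1-yl}triphenylphosphonium bromide; 19 (2E,4E,6E)-2,7-dimethylocta-2,4,6-trienedial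
Product: 21 (2E,4E,6E,8E,10E,12E)-13-[(4R)-4-hydroxy-2,6,6-trimethylcyclohex-1-en-1-yl]-2,7,11-trimethyltrideca-2,4,6,8,10,12-hexaenal, via phosphorus ylide 20 (not isolated)
Conditions: 19 (2 equiv), NaOMe (1.1 equiv, slow addition), MeOH/CH2Cl2, 0 °C to rt; then heptane, 80 °C
Reagents that add atoms: none
Why: Wittig olefination forms C11=C12; the excess of the symmetrical dialdehyde and slow addition of base hold the reaction at mono-olefination, and heating equilibrates the new double bond to E.

**Step 13**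
Reactants: 21 (2E,4E,6E,8E,10E,12E)-13-[(4R)-4-hydroxy-2,6,6-trimethylcyclohex-1-en-1-yl]-2,7,11-trimethyltrideca-2,4,6,8,10,12-hexaenal
Product: 22 (2E,4E,6E,8E,10E,12E)-13-[(4R)-4-hydroxy-2,6,6-trimethylcyclohex-1-en-1-yl]-2,7,11-trimethyltrideca-2,4,6,8,10,12-hexaen-1-ol
Conditions: NaBH4, MeOH/THF, 0 °C
Reagents that add atoms: none
Why: Chemoselective 1,2-reduction of the polyenal to the polyenol by NaBH4.

**Step 14**
Reactants: 22 (2E,4E,6E,8E,10E,12E)-13-[(4R)-4-hydroxy-2,6,6-trimethylcyclohex-1-en-1-yl]-2,7,11-trimethyltrideca-2,4,6,8,10,12-hexaen-1-ol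
Product: 23 {(2E,4E,6E,8E,10E,12E)-13-[(4R)-4-hydroxy-2,6,6-trimethylcyclohex-1-en-1-yl]-2,7,11-trimethyltrideca-2,4,6,8,10,12-hexaen-1-yl}triphenylphosphonium bromide
Conditions: Ph3P·HBr, MeOH/CH2Cl2, 0 °C to rt
Reagents that add atoms: triphenylphosphine hydrobromide [Br-].c1ccc(cc1)[PH+](c1ccccc1)c1ccccc1
Why: Phosphonium salt formation as in step 11 through the highly delocalised polyenyl cation, as for retinol; the homoallylic ring hydroxyl is inert.

**Step 15**
Reactants: 24 (R)-alpha-ionone, (3E)-4-[(1R)-2,6,6-trimethylcyclohex-2-en-1-yl]but-3-en-2-one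
Product: 25 (2E,4E)-3-methyl-5-[(1R)-2,6,6-trimethylcyclohex-2-en-1-yl]penta-2,4-dienenitrile
Conditions: (EtO)2P(O)CH2CN, NaH, THF, 0 °C to rt; chromatography
Reagents that add atoms: diethyl cyanomethylphosphonate CCOP(=O)(CC#N)OCC
Why: Horner–Wadsworth–Emmons olefination of the methyl ketone; the weakly basic phosphonate anion does not deprotonate C6', so the stereocentre is kept, and the (2E) isomer is separated from the minor (2Z) isomer by chromatography.

**Step 16**
Reactants: 25 (2E,4E)-3-methyl-5-[(1R)-2,6,6-trimethylcyclohex-2-en-1-yl]penta-2,4-dienenitrile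
Product: 26 (2E,4E)-3-methyl-5-[(1R)-2,6,6-trimethyl-4-oxocyclohex-2-en-1-yl]penta-2,4-dienenitrile
Conditions: t-BuOOH (5 equiv), Rh2(caprolactamate)4 (1 mol%), K2CO3, CH2Cl2, rt
Reagents that add atoms: tert-butyl hydroperoxide CC(C)(C)OO
Why: Radical allylic oxidation (tert-butylperoxyl chain) of C3', the only allylic ring methylene, to the enone, a transformation known for alpha-ionone itself; the tertiary C6'–H is shielded by the gem-dimethyl group and the side chain.

**Step 17**
Reactants: 26 (2E,4E)-3-methyl-5-[(1R)-2,6,6-trimethyl-4-oxocyclohex-2-en-1-yl]penta-2,4-dienenitrile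
Product: 27 (2E,4E)-5-[(1R,4R)-4-hydroxy-2,6,6-trimethylcyclohex-2-en-1-yl]-3-methylpenta-2,4-dienenitrile
Conditions: LiBH(s-Bu)3 (1.1 equiv), THF, −78 °C; H2O
Reagents that add atoms: none
Why: The bulky hydride adds 1,2 to the beta,beta-disubstituted ring enone from the face away from the axial methyl group at C1' (the 1,3-diaxial approach is blocked); with the C6' side chain pseudo-axial this equatorial attack places the hydroxyl pseudo-axial and trans to the chain, which is (3'R).

**Step 18**
Reactants: 27 (2E,4E)-5-[(1R,4R)-4-hydroxy-2,6,6-trimethylcyclohex-2-en-1-yl]-3-methylpenta-2,4-dienenitrile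
Product: 29 (2E,4E)-5-[(1R,4R)-4-hydroxy-2,6,6-trimethylcyclohex-2-en-1-yl]-3-methylpenta-2,4-dienal, via aldimine 28 (not isolated)
Conditions: i-Bu2AlH (2.5 equiv), CH2Cl2, −78 °C; aq. potassium sodium tartrate, then wet silica gel
Reagents that add atoms: water O
Why: Partial reduction of the nitrile: after the hydroxyl has consumed one equivalent, i-Bu2AlH adds once to the nitrile and the aldimine is hydrolysed to the aldehyde under near-neutral conditions that spare the acid-sensitive allylic alcohol.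

**Step 19**
Reactants: 23 {(2E,4E,6E,8E,10E,12E)-13-[(4R)-4-hydroxy-2,6,6-trimethylcyclohex-1-en-1-yl]-2,7,11-trimethyltrideca-2,4,6,8,10,12-hexaen-1-yl}triphenylphosphonium bromide; 29 (2E,4E)-5-[(1R,4R)-4-hydroxy-2,6,6-trimethylcyclohex-2-en-1-yl]-3-methylpenta-2,4-dienal
Product: 31 (3R,3'R,6'R)-beta,epsilon-carotene-3,3'-diol (lutein), via phosphorus ylide 30 (not isolated)
Conditions: NaOMe (1.2 equiv), MeOH/CH2Cl2, 0 °C to rt; then heptane, 80 °C; crystallisation
Reagents that add atoms: none
Why: Wittig olefination forms C11'=C12'; the mild alkoxide base leaves the allylic 3'-hydroxyl untouched, and the Z/E mixture at the new double bond is equilibrated thermally to the all-E polyene, which crystallises.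

**Step 20**
Reactants: 31 (3R,3'R,6'R)-beta,epsilon-carotene-3,3'-diol; 32 (9Z,12Z,15Z)-octadeca-9,12,15-trienoic acid (alpha-linolenic acid)
Product: 33 (3R,3'R,6'R)-beta,epsilon-carotene-3,3'-diyl bis[(9Z,12Z,15Z)-octadeca-9,12,15-trienoate]
Conditions: 32 (2.5 equiv), N,N'-dicyclohexylcarbodiimide (2.6 equiv), DMAP (0.2 equiv), CH2Cl2, 0 °C to rt
Reagents that add atoms: none
Why: Steglich esterification (carbodiimide activation, acyl transfer by DMAP) acylates both secondary hydroxyls with retention at C3 and C3' and without affecting the skipped Z-triene of the acid or the polyene.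

**Compound list**

1 | 3-methylbut-2-en-1-ol | CC(C)=CCO | starting material
2 | 3-methylbut-2-enoyl chloride | CC(C)=CC(=O)Cl | starting material
3 | 3-methylbut-2-en-1-yl 3-methylbut-2-enoate | CC(C)=CCOC(=O)C=C(C)C | intermediate
4 | trimethyl{[3-methyl-1-(3-methylbut-2-en-1-yloxy)buta-1,3-dien-1-yl]oxy}silane | C=C(C)C=C(OCC=C(C)C)O[Si](C)(C)C | intermediate (not isolated)
5 | trimethylsilyl 3,3-dimethyl-2-(prop-1-en-2-yl)pent-4-enoate (racemic) | C=CC(C)(C)C(C(C)=C)C(=O)O[Si](C)(C)C | intermediate (not isolated)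
6 | 3,3-dimethyl-2-(prop-1-en-2-yl)pent-4-enoic acid (racemic) | C=CC(C)(C)C(C(C)=C)C(=O)O | intermediate
7 | methyl 3,3-dimethyl-2-(prop-1-en-2-yl)pent-4-enoate (racemic) | C=CC(C)(C)C(C(C)=C)C(=O)OC | intermediate
8 | methyl 3,3-dimethyl-2-(prop-1-en-2-yl)-5-(4,4,5,5-tetramethyl-1,3,2-dioxaborolan-2-yl)pentanoate (racemic) | COC(=O)C(C(C)=C)C(C)(C)CCB1OC(C)(C)C(C)(C)O1 | intermediate (not isolated)
9 | methyl 5-hydroxy-3,3-dimethyl-2-(prop-1-en-2-yl)pentanoate (racemic) | COC(=O)C(C(C)=C)C(C)(C)CCO | intermediate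
10 | methyl 3,3-dimethyl-5-oxo-2-(prop-1-en-2-yl)pentanoate (racemic) | COC(=O)C(C(C)=C)C(C)(C)CC=O | intermediate
11 | methyl (4R)-4-hydroxy-2,6,6-trimethylcyclohex-1-ene-1-carboxylate | O[C@@H]1CC(C)=C(C(=O)OC)C(C)(C)C1 | intermediate
12 | (1R)-4-(hydroxymethyl)-3,5,5-trimethylcyclohex-3-en-1-ol | O[C@@H]1CC(C)=C(CO)C(C)(C)C1 | intermediate
13 | {[(4R)-4-hydroxy-2,6,6-trimethylcyclohex-1-en-1-yl]methyl}triphenylphosphonium bromide | O[C@@H]1CC(C)=C(C[P+](c2ccccc2)(c2ccccc2)c2ccccc2)C(C)(C)C1.[Br-] | intermediate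
14 | ethyl (2E)-3-methyl-4-oxobut-2-enoate | CCOC(=O)/C=C(C)/C=O | starting material
15 | ylide of 13, (1R)-3,5,5-trimethyl-4-[(triphenyl-lambda5-phosphanylidene)methyl]cyclohex-3-en-1-ol | O[C@@H]1CC(C)=C(C=P(c2ccccc2)(c2ccccc2)c2ccccc2)C(C)(C)C1 | intermediate (not isolated)
16 | ethyl (2E,4E)-5-[(4R)-4-hydroxy-2,6,6-trimethylcyclohex-1-en-1-yl]-3-methylpenta-2,4-dienoate | O[C@@H]1CC(C)=C(/C=C/C(C)=C/C(=O)OCC)C(C)(C)C1 | intermediate
17 | (2E,4E)-5-[(4R)-4-hydroxy-2,6,6-trimethylcyclohex-1-en-1-yl]-3-methylpenta-2,4-dien-1-ol | O[C@@H]1CC(C)=C(/C=C/C(C)=C/CO)C(C)(C)C1 | intermediate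
18 | {(2E,4E)-5-[(4R)-4-hydroxy-2,6,6-trimethylcyclohex-1-en-1-yl]-3-methylpenta-2,4-dien-1-yl}triphenylphosphonium bromide | O[C@@H]1CC(C)=C(/C=C/C(C)=C/C[P+](c2ccccc2)(c2ccccc2)c2ccccc2)C(C)(C)C1.[Br-] | intermediate
19 | (2E,4E,6E)-2,7-dimethylocta-2,4,6-trienedial | O=C/C(C)=C/C=C/C=C(C)/C=O | starting material
20 | ylide of 18 | O[C@@H]1CC(C)=C(/C=C/C(C)=C/C=P(c2ccccc2)(c2ccccc2)c2ccccc2)C(C)(C)C1 | intermediate (not isolated)
21 | (2E,4E,6E,8E,10E,12E)-13-[(4R)-4-hydroxy-2,6,6-trimethylcyclohex-1-en-1-yl]-2,7,11-trimethyltrideca-2,4,6,8,10,12-hexaenal | O[C@@H]1CC(C)=C(/C=C/C(C)=C/C=C/C(C)=C/C=C/C=C(C)/C=O)C(C)(C)C1 | intermediate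
22 | (2E,4E,6E,8E,10E,12E)-13-[(4R)-4-hydroxy-2,6,6-trimethylcyclohex-1-en-1-yl]-2,7,11-trimethyltrideca-2,4,6,8,10,12-hexaen-1-ol | O[C@@H]1CC(C)=C(/C=C/C(C)=C/C=C/C(C)=C/C=C/C=C(C)/CO)C(C)(C)C1 | intermediate
23 | {(2E,4E,6E,8E,10E,12E)-13-[(4R)-4-hydroxy-2,6,6-trimethylcyclohex-1-en-1-yl]-2,7,11-trimethyltrideca-2,4,6,8,10,12-hexaen-1-yl}triphenylphosphonium bromide | O[C@@H]1CC(C)=C(/C=C/C(C)=C/C=C/C(C)=C/C=C/C=C(C)/C[P+](c2ccccc2)(c2ccccc2)c2ccccc2)C(C)(C)C1.[Br-] | intermediate
24 | (R)-alpha-ionone, (3E)-4-[(1R)-2,6,6-trimethylcyclohex-2-en-1-yl]but-3-en-2-one | CC(=O)/C=C/[C@H]1C(C)=CCCC1(C)C | starting material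
25 | (2E,4E)-3-methyl-5-[(1R)-2,6,6-trimethylcyclohex-2-en-1-yl]penta-2,4-dienenitrile | N#C/C=C(C)/C=C/[C@H]1C(C)=CCCC1(C)C | intermediate
26 | (2E,4E)-3-methyl-5-[(1R)-2,6,6-trimethyl-4-oxocyclohex-2-en-1-yl]penta-2,4-dienenitrile | N#C/C=C(C)/C=C/[C@H]1C(C)=CC(=O)CC1(C)C | intermediate
27 | (2E,4E)-5-[(1R,4R)-4-hydroxy-2,6,6-trimethylcyclohex-2-en-1-yl]-3-methylpenta-2,4-dienenitrile | N#C/C=C(C)/C=C/[C@H]1C(C)=C[C@H](O)CC1(C)C | intermediate
28 | (2E,4E)-5-[(1R,4R)-4-hydroxy-2,6,6-trimethylcyclohex-2-en-1-yl]-3-methylpenta-2,4-dien-1-imine (formed as its aluminium derivative, freed on work-up) | N=C/C=C(C)/C=C/[C@H]1C(C)=C[C@H](O)CC1(C)C | intermediate (not isolated)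
29 | (2E,4E)-5-[(1R,4R)-4-hydroxy-2,6,6-trimethylcyclohex-2-en-1-yl]-3-methylpenta-2,4-dienal | O=C/C=C(C)/C=C/[C@H]1C(C)=C[C@H](O)CC1(C)C | intermediate
30 | ylide of 23 | O[C@@H]1CC(C)=C(/C=C/C(C)=C/C=C/C(C)=C/C=C/C=C(C)/C=P(c2ccccc2)(c2ccccc2)c2ccccc2)C(C)(C)C1 | intermediate (not isolated)
31 | (3R,3'R,6'R)-beta,epsilon-carotene-3,3'-diol (lutein) | O[C@@H]1CC(C)=C(/C=C/C(C)=C/C=C/C(C)=C/C=C/C=C(C)/C=C/C=C(C)/C=C/[C@H]2C(C)=C[C@H](O)CC2(C)C)C(C)(C)C1 | intermediate
32 | (9Z,12Z,15Z)-octadeca-9,12,15-trienoic acid | CC/C=C\C/C=C\C/C=C\CCCCCCCC(=O)O | starting material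
33 | (3R,3'R,6'R)-beta,epsilon-carotene-3,3'-diyl bis[(9Z,12Z,15Z)-octadeca-9,12,15-trienoate] | CC/C=C\C/C=C\C/C=C\CCCCCCCC(=O)O[C@@H]1CC(C)=C(/C=C/C(C)=C/C=C/C(C)=C/C=C/C=C(C)/C=C/C=C(C)/C=C/[C@H]2C(C)=C[C@H](OC(=O)CCCCCCC/C=C\C/C=C\C/C=C\CC)CC2(C)C)C(C)(C)C1 | target

**Step count**

Total: 20 steps. Longest linear sequence: 16 steps (steps 1 to 14, 19 and 20); the ring B branch (steps 15 to 18) has 4 steps.

**Steps most likely to fail**

Step 6 (proposed new method). Soft enolisation of the alpha-branched ester may be too slow, the base may instead move the isopropenyl double bond into conjugation (which stops the reaction), facial selectivity at the aldehyde may be poor, or water may be lost from the product by vinylogous elimination. The fallback sets out from 10 and returns at 11, using known chemistry. Me2AlCl (CH2Cl2, −78 °C to 0 °C, aq. HCl work-up) promotes the carbonyl-ene cyclisation in which the isopropenyl group is the ene partner, a known route from 5-methylhex-5-enals to 3-methylenecyclohexanols; this forms the same C3–C4 bond and gives racemic methyl 4-hydroxy-6,6-dimethyl-2-methylidenecyclohexane-1-carboxylate F1. Catalytic NaOMe in MeOH then moves the exocyclic double bond into conjugation to give racemic methyl 4-hydroxy-2,6,6-trimethylcyclohex-1-ene-1-carboxylate F2. Esterification with (S)-2-methoxy-2-phenylacetic acid (N,N'-dicyclohexylcarbodiimide, DMAP) gives the diastereomeric esters methyl (4R)-4-{[(2S)-2-methoxy-2-phenylacetyl]oxy}-2,6,6-trimethylcyclohex-1-ene-1-carboxylate F3 and its (4S) diastereomer F4, which are separated by chromatography or crystallisation. Methanolysis of F3 (catalytic K2CO3, MeOH) returns 11.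

Step 16. Hydrogen abstraction may occur at the doubly allylic C6'–H (loss of the stereocentre, peroxide formation), or the conjugated diene nitrile may be attacked. The fallback sets out from 24 and returns at 27; it moves the oxidation ahead of the chain extension, onto the protected C13 ketone, the substrate type for which this oxidation is established. Ketalisation without double-bond migration (1,2-bis(trimethylsilyloxy)ethane, catalytic Me3SiOTf, CH2Cl2, −78 °C) gives 2-methyl-2-{(E)-2-[(1R)-2,6,6-trimethylcyclohex-2-en-1-yl]ethenyl}-1,3-dioxolane F5. Allylic oxidation as in step 16 gives the 4-oxo ketal F6, and LiBH(s-Bu)3 as in step 17 gives the (1R,4R)-4-hydroxy ketal F7. Mild hydrolysis (pyridinium p-toluenesulfonate, acetone/H2O) gives (3E)-4-[(1R,4R)-4-hydroxy-2,6,6-trimethylcyclohex-2-en-1-yl]but-3-en-2-one F8. Horner–Wadsworth–Emmons olefination with diethyl cyanomethylphosphonate and NaH then gives 27.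

Step 17. Hydride may be delivered from the other face (epimer at C3'), or conjugate reduction may compete. The fallback sets out from 26 and returns at 27. A small hydride is used (NaBH4, CeCl3·7H2O, MeOH, 0 °C) and the cis epimer (2E,4E)-5-[(1R,4S)-4-hydroxy-2,6,6-trimethylcyclohex-2-en-1-yl]-3-methylpenta-2,4-dienenitrile F9 is separated. It is inverted by a Mitsunobu reaction (4-nitrobenzoic acid, PPh3, diisopropyl azodicarboxylate, THF, 0 °C) to the (1R,4R) 4-nitrobenzoate F10. Methanolysis (catalytic K2CO3, MeOH) gives 27.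

**Further compounds**

F1 | step 6 | methyl 4-hydroxy-6,6-dimethyl-2-methylidenecyclohexane-1-carboxylate (racemic, both relative configurations) | COC(=O)C1C(=C)CC(O)CC1(C)C
F2 | step 6 | methyl 4-hydroxy-2,6,6-trimethylcyclohex-1-ene-1-carboxylate (racemic) | COC(=O)C1=C(C)CC(O)CC1(C)C
F3 | step 6 | methyl (4R)-4-{[(2S)-2-methoxy-2-phenylacetyl]oxy}-2,6,6-trimethylcyclohex-1-ene-1-carboxylate | O=C(O[C@@H]1CC(C)=C(C(=O)OC)C(C)(C)C1)[C@@H](OC)c1ccccc1
F4 | step 6 | methyl (4S)-4-{[(2S)-2-methoxy-2-phenylacetyl]oxy}-2,6,6-trimethylcyclohex-1-ene-1-carboxylate | O=C(O[C@H]1CC(C)=C(C(=O)OC)C(C)(C)C1)[C@@H](OC)c1ccccc1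
F5 | step 16 | 2-methyl-2-{(E)-2-[(1R)-2,6,6-trimethylcyclohex-2-en-1-yl]ethenyl}-1,3-dioxolane | CC1(OCCO1)/C=C/[C@H]1C(C)=CCCC1(C)C
F6 | step 16 | (4R)-3,5,5-trimethyl-4-[(E)-2-(2-methyl-1,3-dioxolan-2-yl)ethenyl]cyclohex-2-en-1-one | CC1(OCCO1)/C=C/[C@H]1C(C)=CC(=O)CC1(C)C
F7 | step 16 | (1R,4R)-3,5,5-trimethyl-4-[(E)-2-(2-methyl-1,3-dioxolan-2-yl)ethenyl]cyclohex-2-en-1-ol | CC1(OCCO1)/C=C/[C@H]1C(C)=C[C@H](O)CC1(C)C
F8 | step 16 | (3E)-4-[(1R,4R)-4-hydroxy-2,6,6-trimethylcyclohex-2-en-1-yl]but-3-en-2-one | CC(=O)/C=C/[C@H]1C(C)=C[C@H](O)CC1(C)C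
F9 | step 17 | (2E,4E)-5-[(1R,4S)-4-hydroxy-2,6,6-trimethylcyclohex-2-en-1-yl]-3-methylpenta-2,4-dienenitrile | N#C/C=C(C)/C=C/[C@H]1C(C)=C[C@@H](O)CC1(C)C
F10 | step 17 | (1R,4R)-4-[(1E,3E)-4-cyano-3-methylbuta-1,3-dien-1-yl]-3,5,5-trimethylcyclohex-2-en-1-yl 4-nitrobenzoate | N#C/C=C(C)/C=C/[C@H]1C(C)=C[C@H](OC(=O)c2ccc(cc2)[N+](=O)[O-])CC1(C)C
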